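The constants set two clocks: 13.7 min is the lifetime of starting material, and 24.4 min is the lifetime of partner.

    starting material → open intermediate (k1 = 0.073 min⁻¹)
    partner → second intermediate (k2 = 0.041 min⁻¹)
    starting material + open intermediate → side product (k3 = 0.067 L mol⁻¹ min⁻¹)
    open intermediate + second intermediate → target (k4 = 0.19 L mol⁻¹ min⁻¹)

all flasks: partner 0.240 M
- east: starting material 0.20 M (fed, over 2.00 h); time 2.5 h; all but starting material at the start; starting material goes in evenly over 2.00 h, the run ends at 2.5 h
- north-west: starting material 0.20 M; a single well-mixed tank run continuously and read at steady state, 2.5 h in it on average
- west: starting material 0.20 M; time 2.5 h; a tube with plug flow, the mixed feed as stated, residence time 2.5 h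
- north-east: starting material 0.20 M; time 2.5 h; a closed flask charged with all of it at once and left for 2.5 h

- percent here means starting material units held: one side product counts as two
- the stated concentrations are those of everything mixed, before any reaction; amounts are the same in each set-up
- the feed brings no volume worth counting
- run time (east): 2.5 h

1. the set-up with the highest amount of open intermediate at the outlet or at the end, in percent of the starting material put in ("none" if the first two lie within 2 percentage points) (east / north-west / west / north-east / none)
2. amount of open intermediate at the outlet or at the end, in percent of the starting material put in, east
3. amount of open intermediate at the outlet or at the end, in percent of the starting material put in, north-west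
4. amount of open intermediate at the outlet or at the end, in percent of the starting material put in, west
5. amount of open intermediate at the outlet or at the end, in percent of the starting material put in, north-east

Write I for open intermediate and J for second intermediate. The reckoning is made for the closed north-east flask. The west tube with plug flow follows the same course over its residence time.

First, the main step by itself. The 150 min in the north-east flask span 11.0 lifetimes of starting material, so nearly all of it becomes I, and I stands at 100% of the charge.

Second, partner and the step to target are added. Partner turns into J well within the run. Starting material is the limiting reagent, with 0.20 M against 0.240 M of partner. Each target consumes one I and one J, so the difference J − I stays fixed at the surplus S = 0.0400 M. The ratio I/J therefore falls as exp(−t/τ), where τ = 132 min is the surplus lifetime: one over k4 times S. Starting from 0.833, the ratio reaches 0.267 at the end. With J = I + S, this leaves I at 7.27% of the charge.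

Third, the side step is added. Its lifetime for I at the charged concentration is 74.6 min, longer than the 13.7 min of starting material, so it acts briefly. It lowers I and widens S. The late arrival of J pulls the other way. Neither is reckoned, so 7.27% stands for north-east and west. The reckoning stops short of the fed flask and the tank.

The forecast gave 23% east, 24% north-west, 6% west, 6% north-east and best none, judging that “those two land within about a point of each other”.

The simulation gives 20.1% east, 24.2% north-west, 6.93% west and 6.93% north-east, so the best is north-west. The north-east figure lies 0.34 percentage points below the reckoning.

The north-east flask is not at rest at 2.5 h, since it still holds 6.93% open intermediate beside 12.7% side product. The 132 min was reckoned on the surplus as charged. With 12.7% of the charge in side product at 2.5 h, and the rest counted as I and target, partner and J together stand above I by about 0.0654 M. The surplus lifetime in the north-east flask is then 80.4 min. From there to 25.0 h lie 16.8 of these lifetimes. Shrinking the holding by exp(−16.8) brings it to <0.001%. Ten times the time therefore still moves open intermediate by about 6.9 points. The north-east run left that long holds 0% open intermediate.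

The numbers come from no measurement; what happens was integrated by code.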